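Bound the links in the flask from above and from below, using one ratio.

| setting | beta | zeta | flask |
|---|---|---|---|
| solid first end groups | 1.5 M | 1.5 M | 1.5 M |
| second end groups | 1.35 M | 2.7 M | 1.35 M |
| one-sided end groups | 0.030 M | 0.030 M | 0.0300 M |
| temperature | 35 °C | 30 °C | 35 °C |
| remark | the very flask that is asked about, followed so far | run made earlier |  |
| time |  |  | 2.0 d |
beta run (percent of the solid first end groups charged)

| time / h | links / % | solid first end groups / % |
|---|---|---|
| 8.00 | 81.3 | 0.4 |
| 15.0 | 84.0 | 0.4 |
| 25.0 | 83.0 | 1.0 |
| 30.0 | 81.5 | 0 |
| 40.0 | 83.4 | 0 |
| 50.0 | 84.0 | 0 |

zeta run (percent of the solid first end groups charged)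

| time / min | links / % | solid first end groups / % |
|---|---|---|
| 20.0 | 33.6 | 19.4 |
| 40.0 | 62.8 | 0 |
| 60.0 | 77.2 | 0 |
| 80.0 | 85.1 | 0 |
| 90.0 | 87.0 | 1.4 |
| 120 | 91.1 | 0 |

(standard deviation of a reading: 1 percentage point)
- Sunday's: change nothing and wait 15 h more
- Friday's: at 2.0 d take out 90% of the links then present, then wait 15 h
- Saturday's: at 2.0 d add second end groups, 50.0% of the amount charged, then wait 15 h
- Wednesday's: at 2.0 d raise the temperature by 20 K, then wait 15 h
- links that was removed still counts
- the numbers in the tables scatter with a standard deviation of 1 percentage point
- at the start none of the solid first end groups is in solution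
- additions bring no volume worth counting
1. links, in percent of the solid first end groups first charged, at 2.0 d
2. what to do for the largest gain in links; "none" if nothing gains more than 2 percentage points (Sunday's / Friday's / Saturday's / Wednesday's / none)
3. links present, with what was taken out counted in, in percent of the solid first end groups first charged, after Sunday's
4. links present, with what was taken out counted in, in percent of the solid first end groups first charged, after Wednesday's

We start from above, with two ceilings in percent of the solid charged. Each link takes one second end group, so the links cannot pass 90.0%. If each one-sided end group also takes one first end group away from linking, they cannot pass 98.0%. The first ceiling is lower, which marks second end groups as the limiting reagent.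

The beta readings stand flat from 8.00 h, longer than the 120 min in which the zeta run reached 91.1%. We therefore assume that the plateau marks the end of the second end groups. Dividing the rate of link making by the rate at which second end groups disappear removes time:

plateau L = 82.9% ± 0.82 percentage points, from 82.1% to 83.7%

φ = L·c_As/c_B = 92.1%

Here L is the links, c_As and c_B are the charges of solid first end groups and second end groups, and φ is the link share, the links made per second end group used. On our assumption, 0.107 M of the second end groups went elsewhere in the flask.

Our reckoning keeps the flask inside that bracket under Sunday's, Friday's and Wednesday's. Saturday's lifts the φ ceiling to 124%, so links rise to 98.0%, a gain of 15 points.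

The forecast gives 83.2%, inside our bracket, with 83.2%, 81% and Saturday's. Its ground differs from ours: “this looks like an equilibrium”.

The flask gives 82.5%, inside the bracket, then 82.5% and 82.5%. The best choice is Saturday's, with a gain of 16 points.

    first end groups + second end groups → links (k = 0.0311 L mol⁻¹ min⁻¹, Ea = 68.0 kJ mol⁻¹)
    first end groups + one-sided end groups → capped ends (k = 0.791 L mol⁻¹ min⁻¹, Ea = 60.0 kJ mol⁻¹)
    2 second end groups → homo dimer (k = 0.00124 L mol⁻¹ min⁻¹, Ea = 64.0 kJ mol⁻¹)
    solid first end groups ⇌ first end groups, rate k4*(cs4 - [first end groups]) while solid is left; crystals form when [first end groups] > cs4 (solubility = 0.810 M, k = 0.215 min⁻¹)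
    (constants at 35 °C)

For Saturday's to be the wrong choice, a run must show the φ ceiling above the other one. The neighbour flask charged with 0.60 M of solid first end groups has that order: it made 0.570 M of links from 1.23 M of second end groups used, so its own φ is 46.2%, and its φ ceiling, φ·c_B/c_As, of 104% stands above 95.0%. That neighbour ends with first end groups at 0%, 8.6% of its second end groups left, and links at 95.0%.

The data were generated by integration with made-up constants; noise was put on by code.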